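**Retrosynthetic overview** (carotenoid numbering: ring C1–C6, furan CH = C8, chain C9–C15, C15'–C10')
1. Target ⇐ desilylation and ester reduction of a C27 ester ⇐ E-selective Wittig reaction (C11=C12) of a (9Z)-C15 tributylphosphonium salt with a C12 ester-aldehyde (C10 dialdehyde + C2 ylide).
2. C15 dihydrofuran ⇐ gold-catalysed 5-endo cycloisomerisation of an α-hydroxyallene, which turns the allene axis into the C8 centre.
3. Allenol ⇐ anti-SN2' copper hydride reduction of an alkynyl oxirane ⇐ Sonogashira coupling of an ethynyl epoxide with a (Z)-3-iodobut-2-enyl silyl ether.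
4. Ethynyl epoxide ⇐ Ohira–Bestmann alkynylation, oxidation and Sharpless epoxidation (C5, C6) of a cyclohexenylmethanol ⇐ carbonylation of the enol triflate of silylated actinol.
5. Actinol ⇐ ketoisophorone by ene-reductase, then ketoreductase. Ring order: the carbocycle is present from the start, the oxirane (step 7) is temporary, and the dihydrofuran is formed last (step 14).

Assumption: the C9=C10 bond is taken exactly as written in the SMILES (methyl trans to C11, i.e. 9Z, C8 cis to C11); (2E,4E,6E)-2,7-dimethylocta-2,4,6-trienedial is taken as a commercial material.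

Step 1
Reactants: 1 ketoisophorone (2,6,6-trimethylcyclohex-2-ene-1,4-dione)
Product: 2 (6R)-levodione ((6R)-2,2,6-trimethylcyclohexane-1,4-dione)
Conditions: ene-reductase (Old Yellow Enzyme family), NAD+ (cat.), formate dehydrogenase, HCO2Na, KH2PO4/K2HPO4 buffer pH 7.0, 30 °C
Reagents that add atoms: none
Why: Flavin-dependent ene-reductases perform a trans-hydrogenation of this doubly activated C=C bond (biocatalytic asymmetric conjugate reduction), and the enzyme active site fixes the face of addition so that the first stereocentre is formed as (6R).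

Step 2
Reactants: 2 (6R)-levodione
Product: 3 (4R,6R)-actinol ((4R,6R)-4-hydroxy-2,2,6-trimethylcyclohexan-1-one)
Conditions: ketoreductase (levodione-reductase type), NAD+ (cat.), iPrOH (10% v/v), KH2PO4/K2HPO4 buffer pH 7.0, 30 °C
Reagents that add atoms: none
Why: This enzymatic carbonyl reduction touches only the unhindered C4 ketone (C1 is flanked by the gem-dimethyl and methyl carbons) and delivers hydride under catalyst control to give the (4R)-carbinol, the centre that becomes C3 of the target.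

Step 3
Reactants: 3 (4R,6R)-actinol
Product: 4 (4R,6R)-4-[tert-butyl(dimethyl)silyl]oxy-2,2,6-trimethylcyclohexan-1-one
Conditions: TBSCl, imidazole, DMF, rt
Reagents that add atoms: tert-butyldimethylsilyl chloride (CC(C)(C)[Si](C)(C)Cl)
Why: Standard imidazole-promoted silylation of a secondary alcohol; no stereocentre is affected.

Step 4
Reactants: 4 silylated actinol
Product: 6 (4R)-4-[tert-butyl(dimethyl)silyl]oxy-2,6,6-trimethylcyclohex-1-en-1-yl trifluoromethanesulfonate, via lithium enolate 5 (not isolated)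
Conditions: LiN(iPr)2, THF, −78 → 0 °C; then PhNTf2, −78 °C → rt
Reagents that add atoms: N-phenylbis(trifluoromethanesulfonimide) (O=S(=O)(N(c1ccccc1)S(=O)(=O)C(F)(F)F)C(F)(F)F)
Why: Only C6 carries an α-hydrogen, so deprotonation gives a single enolate that is O-triflated (enol triflate formation); the C6 centre is deliberately erased and the carbinol centre is untouched.

Step 5
Reactants: 6 enol triflate
Product: 7 methyl (4R)-4-[tert-butyl(dimethyl)silyl]oxy-2,6,6-trimethylcyclohex-1-ene-1-carboxylate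
Conditions: Pd(OAc)2 (5 mol%), PPh3 (10 mol%), CO (1 atm), MeOH, Et3N, DMF, 50 °C
Reagents that add atoms: carbon monoxide ([C-]#[O+]); methanol (CO)
Why: Palladium-catalysed alkoxycarbonylation of an enol triflate (oxidative addition to zerovalent palladium, CO insertion, methanolysis) installs C7 without touching the silyl ether.

Step 6
Reactants: 7 unsaturated methyl ester
Product: 8 [(4R)-4-[tert-butyl(dimethyl)silyl]oxy-2,6,6-trimethylcyclohex-1-en-1-yl]methanol
Conditions: iBu2AlH (2.5 equiv), CH2Cl2, −78 → 0 °C; potassium sodium tartrate work-up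
Reagents that add atoms: none
Why: Aluminium hydride reduction of a conjugated ester gives the allylic alcohol by 1,2-reduction only.

Step 7
Reactants: 8 allylic alcohol
Product: 9 [(1R,4S,6R)-4-[tert-butyl(dimethyl)silyl]oxy-2,2,6-trimethyl-7-oxabicyclo[4.1.0]heptan-1-yl]methanol
Conditions: Ti(OiPr)4 (20 mol%), D-(−)-diethyl tartrate (24 mol%), tBuOOH, 4 Å molecular sieves, CH2Cl2, −20 °C
Reagents that add atoms: tert-butyl hydroperoxide (CC(C)(C)OO)
Why: Katsuki–Sharpless asymmetric epoxidation: the D-(−)-tartrate/titanium catalyst delivers oxygen to the alkene face anti to the silyloxy group (reagent control), which sets C5 and C6 and thereby the C5–O bond of the target as (5R).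

Step 8
Reactants: 9 epoxy alcohol
Product: 10 (1S,4S,6R)-4-[tert-butyl(dimethyl)silyl]oxy-2,2,6-trimethyl-7-oxabicyclo[4.1.0]heptane-1-carbaldehyde
Conditions: Dess–Martin periodinane, pyridine, CH2Cl2, 0 °C → rt
Reagents that add atoms: none
Why: Mild periodinane oxidation of a primary alcohol; the aldehyde has no α-hydrogen, so the epoxide centres cannot epimerise (the descriptor at C1 changes only through CIP priorities).

Step 9
Reactants: 10 epoxy aldehyde
Product: 11 (1R,4S,6R)-4-[tert-butyl(dimethyl)silyl]oxy-1-ethynyl-2,2,6-trimethyl-7-oxabicyclo[4.1.0]heptane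
Conditions: dimethyl (1-diazo-2-oxopropyl)phosphonate, K2CO3, MeOH, 0 °C → rt
Reagents that add atoms: dimethyl (1-diazo-2-oxopropyl)phosphonate (COP(=O)(OC)C(=[N+]=[N-])C(C)=O)
Why: Seyferth–Gilbert homologation in the Ohira–Bestmann variant converts the non-enolisable aldehyde into the terminal alkyne (C8) under mildly basic conditions that leave the epoxide intact.

Step 10
Reactants: 12 but-2-yn-1-ol
Product: 14 (2Z)-3-iodobut-2-en-1-ol, via cyclic alkenylaluminate 13 (not isolated)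
Conditions: NaAlH2(OCH2CH2OMe)2, THF, 0 °C → rt; then I2, THF, −78 °C
Reagents that add atoms: iodine (II)
Why: Alkoxide-directed trans-hydroalumination places aluminium on C3 cis to the CH2O group in a five-membered aluminate, and iodinolysis with retention gives only the (Z)-iodide.

Step 11
Reactants: 14 (2Z)-3-iodobut-2-en-1-ol
Product: 15 triethyl{[(2Z)-3-iodobut-2-en-1-yl]oxy}silane
Conditions: TESCl, imidazole, CH2Cl2, 0 °C
Reagents that add atoms: chlorotriethylsilane (CC[Si](Cl)(CC)CC)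
Why: Silylation masks the hydroxyl, which would otherwise cyclise onto the alkyne or allene in later steps, and TES can later be removed in the presence of the secondary TBS ether.

Step 12
Reactants: 11 ethynyl epoxide; 15 (Z)-vinyl iodide
Product: 16 (1R,4S,6R)-4-[tert-butyl(dimethyl)silyl]oxy-2,2,6-trimethyl-1-[(3Z)-3-methyl-5-(triethylsilyloxy)pent-3-en-1-yn-1-yl]-7-oxabicyclo[4.1.0]heptane
Conditions: Pd(PPh3)4 (5 mol%), CuI (10 mol%), iPr2NH, THF, rt
Reagents that add atoms: none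
Why: Sonogashira coupling of a terminal alkyne with a vinyl iodide proceeds at room temperature with retention of the (Z)-alkene geometry, which becomes the 9Z bond of the target.

Step 13
Reactants: 16 epoxy enyne
Product: 18 (1R,5S,aS)-5-[tert-butyl(dimethyl)silyl]oxy-1,3,3-trimethyl-2-[(3Z)-3-methyl-5-(triethylsilyloxy)penta-1,3-dien-1-ylidene]cyclohexan-1-ol, via tertiary silyl ether 17 (not isolated)
Conditions: chloro[1,3-bis(2,6-diisopropylphenyl)imidazol-2-ylidene]copper, (IPr)CuCl (5 mol%), NaOtBu (6 mol%), (EtO)2MeSiH (2 equiv), toluene, 0 °C → rt; then K2CO3, MeOH, 0 °C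
Reagents that add atoms: none
Why: Copper hydride SN2' reduction of a propargylic oxirane (syn-hydrocupration, then anti-β-alkoxide elimination) delivers hydride to C8 anti to the breaking C6–O bond, so by centre-to-axis transfer the side chain lies on the same side as the retained tertiary C5–O bond, i.e. the (aS)-allene.

Step 14
Reactants: 18 α-hydroxyallene
Product: 19 tert-butyl(dimethyl){[(2R,6S,7aR)-4,4,7a-trimethyl-2-[(2Z)-4-(triethylsilyloxy)but-2-en-2-yl]-2,4,5,6,7,7a-hexahydro-1-benzofuran-6-yl]oxy}silane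
Conditions: AuCl3 (2 mol%), THF, 0 °C → rt, dark
Reagents that add atoms: none
Why: In this gold-catalysed 5-endo cycloisomerisation of an α-hydroxyallene the tertiary hydroxyl attacks the gold-activated allene terminus C8 in the plane of the C6 substituents and protodeauration follows, so the allene axis is converted stereospecifically into the C8 centre with the side chain trans to the angular methyl, i.e. (2R).

Step 15
Reactants: 19 bis-silylated dihydrofuran
Product: 20 (2Z)-3-[(2R,6S,7aR)-6-[tert-butyl(dimethyl)silyl]oxy-4,4,7a-trimethyl-2,4,5,6,7,7a-hexahydro-1-benzofuran-2-yl]but-2-en-1-ol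
Conditions: HF·pyridine, excess pyridine, THF, 0 °C
Reagents that add atoms: none
Why: Buffered fluoride cleaves the primary allylic TES ether far faster than the hindered secondary TBS ether (selective desilylation), and the pyridine buffer protects the doubly allylic C8–O bond from ionisation.

Step 16
Reactants: 20 allylic alcohol
Product: 21 {[(2R,6S,7aR)-2-[(2Z)-4-bromobut-2-en-2-yl]-4,4,7a-trimethyl-2,4,5,6,7,7a-hexahydro-1-benzofuran-6-yl]oxy}(tert-butyl)dimethylsilane
Conditions: CBr4, PPh3, 2,6-lutidine (cat.), CH2Cl2, −20 → 0 °C; short silica plug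
Reagents that add atoms: carbon tetrabromide (BrC(Br)(Br)Br)
Why: The Appel reaction converts the primary allylic alcohol into the bromide by SN2 displacement under neutral conditions, which keeps the 9Z geometry and the acid-labile C8 centre.

Step 17
Reactants: 21 allylic bromide
Product: 22 tributyl[(2Z)-3-[(2R,6S,7aR)-6-[tert-butyl(dimethyl)silyl]oxy-4,4,7a-trimethyl-2,4,5,6,7,7a-hexahydro-1-benzofuran-2-yl]but-2-en-1-yl]phosphonium bromide
Conditions: PBu3, MeCN, rt
Reagents that add atoms: tributylphosphine (CCCCP(CCCC)CCCC)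
Why: SN2 quaternisation of the primary allylic bromide by the nucleophilic trialkylphosphine occurs at room temperature without acid.

Step 18
Reactants: 23 (2E,4E,6E)-2,7-dimethylocta-2,4,6-trienedial (3 equiv)
Product: 24 ethyl (2E,4E,6E,8E)-4,9-dimethyl-10-oxodeca-2,4,6,8-tetraenoate
Conditions: Ph3P=CHCO2Et (1 equiv), CH2Cl2, 0 °C → rt; excess dialdehyde recovered
Reagents that add atoms: (ethoxycarbonylmethylene)triphenylphosphorane (CCOC(=O)C=P(c1ccccc1)(c1ccccc1)c1ccccc1)
Why: Wittig olefination with a stabilised ylide is E-selective, and the excess of the symmetrical dialdehyde limits reaction to one end.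

Step 19
Reactants: 22 C15 phosphonium bromide; 24 C12 ester-aldehyde
Product: 26 ethyl (2E,4E,6E,8E,10E,12Z)-13-[(2R,6S,7aR)-6-[tert-butyl(dimethyl)silyl]oxy-4,4,7a-trimethyl-2,4,5,6,7,7a-hexahydro-1-benzofuran-2-yl]-4,9-dimethyltetradeca-2,4,6,8,10,12-hexaenoate, via phosphonium ylide 25 (not isolated)
Conditions: NaN(SiMe3)2, THF, −78 °C; then 24, −78 → 0 °C, dark
Reagents that add atoms: none
Why: Wittig olefination with an allylic tributylphosphonium ylide is strongly E-selective for the new C11=C12 bond, attacks only the aldehyde of 24, and at low temperature leaves the existing 9Z bond and the C8 centre (whose hydrogen is not deprotonated) unchanged.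

Step 20
Reactants: 26 C27 ester
Product: 27 (2E,4E,6E,8E,10E,12Z)-13-[(2R,6S,7aR)-6-[tert-butyl(dimethyl)silyl]oxy-4,4,7a-trimethyl-2,4,5,6,7,7a-hexahydro-1-benzofuran-2-yl]-4,9-dimethyltetradeca-2,4,6,8,10,12-hexaen-1-ol
Conditions: iBu2AlH (2.5 equiv), CH2Cl2, −78 °C; potassium sodium tartrate work-up, dark
Reagents that add atoms: none
Why: Aluminium hydride 1,2-reduction of the conjugated ester gives the primary allylic alcohol without touching the polyene or the cyclic ether.

Step 21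
Reactants: 27 silylated C27 alcohol
Product: 28 target, (2R,6S,7aR)-2-[(2Z,4E,6E,8E,10E,12E)-14-hydroxy-6,11-dimethyltetradeca-2,4,6,8,10,12-hexaen-2-yl]-4,4,7a-trimethyl-2,4,5,6,7,7a-hexahydro-1-benzofuran-6-ol
Conditions: Bu4NF, THF, rt, dark
Reagents that add atoms: none
Why: Fluoride-mediated desilylation is basic and non-acidic, so the acid-labile doubly allylic ether (C8) and the polyenol survive and no stereocentre is touched.

**Compound list**
1 | ketoisophorone (2,6,6-trimethylcyclohex-2-ene-1,4-dione) | CC1=CC(=O)CC(C)(C)C1=O | starting material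
2 | (6R)-2,2,6-trimethylcyclohexane-1,4-dione | C[C@@H]1CC(=O)CC(C)(C)C1=O | intermediate
3 | (4R,6R)-4-hydroxy-2,2,6-trimethylcyclohexan-1-one | C[C@@H]1C[C@@H](O)CC(C)(C)C1=O | intermediate
4 | (4R,6R)-4-[tert-butyl(dimethyl)silyl]oxy-2,2,6-trimethylcyclohexan-1-one | C[C@@H]1C[C@@H](O[Si](C)(C)C(C)(C)C)CC(C)(C)C1=O | intermediate
5 | lithium (4R)-4-[tert-butyl(dimethyl)silyl]oxy-2,6,6-trimethylcyclohex-1-en-1-olate | CC1=C(O[Li])C(C)(C)C[C@H](O[Si](C)(C)C(C)(C)C)C1 | intermediate
6 | (4R)-4-[tert-butyl(dimethyl)silyl]oxy-2,6,6-trimethylcyclohex-1-en-1-yl trifluoromethanesulfonate | CC1=C(OS(=O)(=O)C(F)(F)F)C(C)(C)C[C@H](O[Si](C)(C)C(C)(C)C)C1 | intermediate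
7 | methyl (4R)-4-[tert-butyl(dimethyl)silyl]oxy-2,6,6-trimethylcyclohex-1-ene-1-carboxylate | CC1=C(C(=O)OC)C(C)(C)C[C@H](O[Si](C)(C)C(C)(C)C)C1 | intermediate
8 | [(4R)-4-[tert-butyl(dimethyl)silyl]oxy-2,6,6-trimethylcyclohex-1-en-1-yl]methanol | CC1=C(CO)C(C)(C)C[C@H](O[Si](C)(C)C(C)(C)C)C1 | intermediate
9 | [(1R,4S,6R)-4-[tert-butyl(dimethyl)silyl]oxy-2,2,6-trimethyl-7-oxabicyclo[4.1.0]heptan-1-yl]methanol (epoxide anti to the silyloxy group) | OC[C@@]12O[C@]1(C)C[C@@H](O[Si](C)(C)C(C)(C)C)CC2(C)C | intermediate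
10 | (1S,4S,6R)-4-[tert-butyl(dimethyl)silyl]oxy-2,2,6-trimethyl-7-oxabicyclo[4.1.0]heptane-1-carbaldehyde | O=C[C@@]12O[C@]1(C)C[C@@H](O[Si](C)(C)C(C)(C)C)CC2(C)C | intermediate
11 | (1R,4S,6R)-4-[tert-butyl(dimethyl)silyl]oxy-1-ethynyl-2,2,6-trimethyl-7-oxabicyclo[4.1.0]heptane | C#C[C@@]12O[C@]1(C)C[C@@H](O[Si](C)(C)C(C)(C)C)CC2(C)C | intermediate
12 | but-2-yn-1-ol | CC#CCO | starting material
13 | sodium 2,2-bis(2-methoxyethoxy)-3-methyl-2,5-dihydro-1,2-oxaaluminol-2-uide (cyclic alkenylaluminate) | CC1=CCO[Al-]1(OCCOC)OCCOC.[Na+] | intermediate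
14 | (2Z)-3-iodobut-2-en-1-ol | C/C(I)=C/CO | intermediate
15 | triethyl{[(2Z)-3-iodobut-2-en-1-yl]oxy}silane | C/C(I)=C/CO[Si](CC)(CC)CC | intermediate
16 | (1R,4S,6R)-4-[tert-butyl(dimethyl)silyl]oxy-2,2,6-trimethyl-1-[(3Z)-3-methyl-5-(triethylsilyloxy)pent-3-en-1-yn-1-yl]-7-oxabicyclo[4.1.0]heptane | C(#C[C@@]12O[C@]1(C)C[C@@H](O[Si](C)(C)C(C)(C)C)CC2(C)C)/C(C)=C\CO[Si](CC)(CC)CC | intermediate
17 | diethoxy(methyl)silyl ether of 18 at the tertiary oxygen (same (1R,5S,aS) configuration) | [H]C(/C(C)=C\CO[Si](CC)(CC)CC)=[C@@]=C1C(C)(C)C[C@H](O[Si](C)(C)C(C)(C)C)C[C@@]1(C)O[Si](C)(OCC)OCC | intermediate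
18 | (1R,5S,aS)-5-[tert-butyl(dimethyl)silyl]oxy-1,3,3-trimethyl-2-[(3Z)-3-methyl-5-(triethylsilyloxy)penta-1,3-dien-1-ylidene]cyclohexan-1-ol (S-configured allene axis; side chain on the face of the tertiary OH) | [H]C(/C(C)=C\CO[Si](CC)(CC)CC)=[C@@]=C1C(C)(C)C[C@H](O[Si](C)(C)C(C)(C)C)C[C@@]1(C)O | intermediate
19 | tert-butyl(dimethyl){[(2R,6S,7aR)-4,4,7a-trimethyl-2-[(2Z)-4-(triethylsilyloxy)but-2-en-2-yl]-2,4,5,6,7,7a-hexahydro-1-benzofuran-6-yl]oxy}silane | C/C(=C/CO[Si](CC)(CC)CC)[C@H]1C=C2C(C)(C)C[C@H](O[Si](C)(C)C(C)(C)C)C[C@@]2(C)O1 | intermediate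
20 | (2Z)-3-[(2R,6S,7aR)-6-[tert-butyl(dimethyl)silyl]oxy-4,4,7a-trimethyl-2,4,5,6,7,7a-hexahydro-1-benzofuran-2-yl]but-2-en-1-ol | C/C(=C/CO)[C@H]1C=C2C(C)(C)C[C@H](O[Si](C)(C)C(C)(C)C)C[C@@]2(C)O1 | intermediate
21 | {[(2R,6S,7aR)-2-[(2Z)-4-bromobut-2-en-2-yl]-4,4,7a-trimethyl-2,4,5,6,7,7a-hexahydro-1-benzofuran-6-yl]oxy}(tert-butyl)dimethylsilane | C/C(=C/CBr)[C@H]1C=C2C(C)(C)C[C@H](O[Si](C)(C)C(C)(C)C)C[C@@]2(C)O1 | intermediate
22 | tributyl[(2Z)-3-[(2R,6S,7aR)-6-[tert-butyl(dimethyl)silyl]oxy-4,4,7a-trimethyl-2,4,5,6,7,7a-hexahydro-1-benzofuran-2-yl]but-2-en-1-yl]phosphonium bromide | C/C(=C/C[P+](CCCC)(CCCC)CCCC)[C@H]1C=C2C(C)(C)C[C@H](O[Si](C)(C)C(C)(C)C)C[C@@]2(C)O1.[Br-] | intermediate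
23 | (2E,4E,6E)-2,7-dimethylocta-2,4,6-trienedial | O=C/C(C)=C/C=C/C=C(C)/C=O | starting material
24 | ethyl (2E,4E,6E,8E)-4,9-dimethyl-10-oxodeca-2,4,6,8-tetraenoate | CCOC(=O)/C=C/C(C)=C/C=C/C=C(C)/C=O | intermediate
25 | allylic tributylphosphonium ylide derived from 22 | C/C(=C/C=P(CCCC)(CCCC)CCCC)[C@H]1C=C2C(C)(C)C[C@H](O[Si](C)(C)C(C)(C)C)C[C@@]2(C)O1 | intermediate
26 | ethyl (2E,4E,6E,8E,10E,12Z)-13-[(2R,6S,7aR)-6-[tert-butyl(dimethyl)silyl]oxy-4,4,7a-trimethyl-2,4,5,6,7,7a-hexahydro-1-benzofuran-2-yl]-4,9-dimethyltetradeca-2,4,6,8,10,12-hexaenoate | C/C(=C/C=C/C(C)=C/C=C/C=C(C)/C=C/C(=O)OCC)[C@H]1C=C2C(C)(C)C[C@H](O[Si](C)(C)C(C)(C)C)C[C@@]2(C)O1 | intermediate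
27 | (2E,4E,6E,8E,10E,12Z)-13-[(2R,6S,7aR)-6-[tert-butyl(dimethyl)silyl]oxy-4,4,7a-trimethyl-2,4,5,6,7,7a-hexahydro-1-benzofuran-2-yl]-4,9-dimethyltetradeca-2,4,6,8,10,12-hexaen-1-ol | C/C(=C/C=C/C(C)=C/C=C/C=C(C)/C=C/CO)[C@H]1C=C2C(C)(C)C[C@H](O[Si](C)(C)C(C)(C)C)C[C@@]2(C)O1 | intermediate
28 | (2R,6S,7aR)-2-[(2Z,4E,6E,8E,10E,12E)-14-hydroxy-6,11-dimethyltetradeca-2,4,6,8,10,12-hexaen-2-yl]-4,4,7a-trimethyl-2,4,5,6,7,7a-hexahydro-1-benzofuran-6-ol | C/C(=C/C=C/C(C)=C/C=C/C=C(C)/C=C/CO)[C@H]1C=C2C(C)(C)C[C@H](O)C[C@@]2(C)O1 | target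

**Totals**
Total step count: 21. Longest linear sequence: 18 steps (steps 1–9, 12–17, 19–21).

**Three steps most likely to fail**

Step 13 (copper hydride SN2' reduction). The risk is incomplete anti selectivity, or competing hydrocupration on a hindered tetrasubstituted oxirane. The fallback avoids the allene altogether, sets out from 11 (with 15) and comes back at 19. Hydroboration of alkyne 11 with pinacolborane (Cp2Zr(H)Cl cat., Et3N cat.) gives (1S,4S,6R)-4-[tert-butyl(dimethyl)silyl]oxy-2,2,6-trimethyl-1-[(E)-2-(4,4,5,5-tetramethyl-1,3,2-dioxaborolan-2-yl)ethenyl]-7-oxabicyclo[4.1.0]heptane F1. Suzuki–Miyaura coupling of this with 15 (Pd(PPh3)4, aqueous K3PO4, THF) gives (1S,4S,6R)-4-[tert-butyl(dimethyl)silyl]oxy-2,2,6-trimethyl-1-[(1E,3Z)-3-methyl-5-(triethylsilyloxy)penta-1,3-dien-1-yl]-7-oxabicyclo[4.1.0]heptane F2. Brief treatment with pyridinium p-toluenesulfonate in CH2Cl2 then triggers the classical 5,6-epoxide to 5,8-furanoid rearrangement. This is not stereoselective at C8, so 19 is obtained together with its (2S,6S,7aR) C8 epimer F3 and the two are separated by chromatography.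

Step 14 (gold cycloisomerisation). The cyclisation needs a chair with three syn-axial groups, and the vinylallene or the doubly allylic product may react further with the Lewis acid. The fallback sets out from 18 and comes back at 19. Electrophilic cyclisation of 18 with N-iodosuccinimide (CH2Cl2, 0 °C) uses the same axis-to-centre transfer and gives tert-butyl{[(2S,6S,7aR)-3-iodo-4,4,7a-trimethyl-2-[(2Z)-4-(triethylsilyloxy)but-2-en-2-yl]-2,4,5,6,7,7a-hexahydro-1-benzofuran-6-yl]oxy}dimethylsilane F4, which has the same spatial arrangement as 19 (the C2 descriptor changes only because iodine raises a CIP priority). Hydrodeiodination (Pd(PPh3)4 cat., HCO2H, Et3N, DMF, 50 °C) then gives 19.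

Step 19 (Wittig coupling). The risks are E/Z erosion at C11=C12, loss of the 9Z geometry, or ring opening of the ylide by expulsion of the C8 alkoxide. The fallback sets out from 21 and comes back at 26. Michaelis–Becker reaction of 21 with NaP(O)(OEt)2 (THF, 0 °C) gives diethyl [(2Z)-3-[(2R,6S,7aR)-6-[tert-butyl(dimethyl)silyl]oxy-4,4,7a-trimethyl-2,4,5,6,7,7a-hexahydro-1-benzofuran-2-yl]but-2-en-1-yl]phosphonate F5. Its anion (NaN(SiMe3)2, THF, −78 °C) undergoes Horner–Wadsworth–Emmons olefination with 24, where the E-alkene arises from a reversible addition and elimination, to give 26.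

**Further compounds**
F1 | step 13 | (1S,4S,6R)-4-[tert-butyl(dimethyl)silyl]oxy-2,2,6-trimethyl-1-[(E)-2-(4,4,5,5-tetramethyl-1,3,2-dioxaborolan-2-yl)ethenyl]-7-oxabicyclo[4.1.0]heptane | CC1(C)OB(/C=C/[C@@]23O[C@]2(C)C[C@@H](O[Si](C)(C)C(C)(C)C)CC3(C)C)OC1(C)C
F2 | step 13 | (1S,4S,6R)-4-[tert-butyl(dimethyl)silyl]oxy-2,2,6-trimethyl-1-[(1E,3Z)-3-methyl-5-(triethylsilyloxy)penta-1,3-dien-1-yl]-7-oxabicyclo[4.1.0]heptane | CC[Si](CC)(CC)OC/C=C(C)\C=C\[C@@]12O[C@]1(C)C[C@@H](O[Si](C)(C)C(C)(C)C)CC2(C)C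
F3 | step 13 | tert-butyl(dimethyl){[(2S,6S,7aR)-4,4,7a-trimethyl-2-[(2Z)-4-(triethylsilyloxy)but-2-en-2-yl]-2,4,5,6,7,7a-hexahydro-1-benzofuran-6-yl]oxy}silane (C8 epimer of 19) | C/C(=C/CO[Si](CC)(CC)CC)[C@@H]1C=C2C(C)(C)C[C@H](O[Si](C)(C)C(C)(C)C)C[C@@]2(C)O1
F4 | step 14 | tert-butyl{[(2S,6S,7aR)-3-iodo-4,4,7a-trimethyl-2-[(2Z)-4-(triethylsilyloxy)but-2-en-2-yl]-2,4,5,6,7,7a-hexahydro-1-benzofuran-6-yl]oxy}dimethylsilane | C/C(=C/CO[Si](CC)(CC)CC)[C@H]1C(I)=C2C(C)(C)C[C@H](O[Si](C)(C)C(C)(C)C)C[C@@]2(C)O1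
F5 | step 19 | diethyl [(2Z)-3-[(2R,6S,7aR)-6-[tert-butyl(dimethyl)silyl]oxy-4,4,7a-trimethyl-2,4,5,6,7,7a-hexahydro-1-benzofuran-2-yl]but-2-en-1-yl]phosphonate | C/C(=C/CP(=O)(OCC)OCC)[C@H]1C=C2C(C)(C)C[C@H](O[Si](C)(C)C(C)(C)C)C[C@@]2(C)O1
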